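# The target by way of a coumarin that stores the Z-alkene

## The problem

The target (18) is a 2'-hydroxychalcone whose ring A carries five substituents, namely the cinnamoyl group at C1', hydroxyls at C2' and C4', a (Z)-3-hydroxy-3-methylbut-1-enyl arm at C3' between them and a methoxy group at C6', so that only C5' bears hydrogen. There is no stereocentre, and the stereochemical content lies in two alkene geometries: the E-enone can be bought with (E)-4-hydroxycinnamic acid, whereas the Z-alkene of the arm is the less stable isomer and must be made and then kept. That arm is the fragile part, a tertiary allylic alcohol conjugated with an electron-rich arene and flanked by two phenols: a trace of acid ionises the carbinol and lets either phenol close a 2,2-dimethylchromene, and light or a metal hydride can turn Z into E. The enone is a Michael acceptor that the 2'-hydroxyl can attack to give a flavanone, and it cannot coexist with the organometallic reagents that build a tertiary carbinol. Protecting groups must therefore leave under neutral conditions, and the ketone has to arrive after the carbinol. The feature that opens the way is a hidden heterocycle: the two alkene carbons of the arm, the carbinol carbon and the oxygen on C2' correspond to C4, C3, C2 and O1 of a 5,7-dioxygenated coumarin, a ring that differs from the arm only by the absence of the two carbinol methyl groups and that holds the alkene cis. Since both oxygens beside C3' end as free hydroxyls, either of them may serve as the ring oxygen.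

## Retrosynthesis

**Unveiling the phenols.** The last cut is at the two aryl O–Si bonds of bis-silyl ether 17. Silicon is chosen because buffered fluoride removes it at neutral pH, which the carbinol arm and the 2'-hydroxychalcone of 18 both tolerate. Acid-labile or hydrogenolysable groups would cost the arm or the alkenes. The forward step only has to keep the medium from turning basic or acidic.

**The ketone.** Cutting the C1'–carbonyl bond of 17 gives aryl bromide 11 and the cinnamoyl N-methoxy-N-methylamide 14. The alternatives, an aldol condensation of a ring A acetophenone or a Friedel–Crafts acylation, need strong base with many free phenols or Lewis acid next to the carbinol. The amide gives a stable tetrahedral adduct (16), so the enone appears only on quench. Metalation is planned on the lithium phenoxide and lithium alkoxide of 11, giving the trilithio species 15. A silyl ether beside the carbon–lithium bond would invite a 1,3 shift of silicon from oxygen to carbon, and the phenoxide removes that risk while saving two protection steps. The forward reaction must give carbonyl rather than conjugate addition to 14.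

**The amide.** Amide 14 comes from phenol 13 by silylation, and 13 from (E)-4-hydroxycinnamic acid 12 by amide formation. Both C–N and O–Si bonds are routine, and the E geometry is bought with 12.

**The carbinol arm (key disconnection).** Both carbon–methyl bonds of 11 are cut at once, which leads back to bromocoumarin 7 and two equivalents of methylmagnesium bromide 8. Against a Z-selective olefination or an alkyne semi-reduction, this cut needs no stereoselective reaction at all, since the cis geometry is a property of the six-membered lactone. The precursor loses the carbinol, the free phenol and the sensitivity to acid. The halogen at C8 of 7 is a spectator toward the Grignard reagent and marks the carbon that will later carry the cinnamoyl group, a group that could not be present while the methyl groups are delivered. The forward reaction must add twice at the carbonyl and not at C4, and the diol must be isolated without acid.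

**Bromine and silicon on the coumarin.** The C8–Br bond of 7 is cut to give silyl ether 6, and the O–Si bond of 6 to give 5-hydroxy-7-methoxycoumarin 5. The carbocycle of 6 is a phloroglucinol-type ring, so an electrophilic bromine source should attack it rather than C3. The silyl group on the C5 oxygen steers the halogen to C8.

**The coumarin.** The C3=C4 bond and the lactone C–O bond of 5 are cut, giving the symmetrical aldehyde 2 and the stabilised ylide 3. An acid-promoted condensation of a symmetrical triphenol with a propiolate ester would be as short, but it would leave two phenols to be told apart by a small difference in acidity. In 2 the two hydroxyls are equivalent, so only one coumarin can form and the methoxy group is necessarily at C7.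

**The methyl ether.** The O–CH3 bond of 2 is cut to give 2,4,6-trihydroxybenzaldehyde 1. Here the three hydroxyls differ sharply: the two beside the formyl group are hydrogen-bonded to it, and the para one is the most acidic and the most nucleophilic.

## Roads not taken

**Alternative 1:** The cut is the C=C bond of the arm itself. In diene A2 the C3' vinyl group and a 1,1-dimethylallyl group are tied through a diphenylsilylene bridge between the C2' oxygen and the carbinol oxygen. A second-generation Hoveyda–Grubbs catalyst would close it by metathesis to the eight-membered dioxasilocine A1, and fluoride would then release 18.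
- Merits: the ring admits only the cis alkene, which is as secure in principle as the lactone. The chalcone is complete before the delicate alkene exists, so no organometallic reagent meets the arm, and no placeholder halogen or aryllithium is needed.
- Weak points: one metathesis partner sits on a quaternary allylic carbon and the ring is eight-membered, so closure should be slow. The enone and the styrene units of A2 are further alkenes open to the carbene. A2 itself needs a vinyl group on a fully substituted ring, a separately built chalcone, and a mixed silylene between a hindered, chelated phenol and a tertiary alcohol.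
- Comparison: in control of geometry the two plans are equal, and this one is better in that the ketone problem never arises. The chosen plan sets against it a one-step entry to the Z-carbinol from 7 with a commodity reagent and an old reaction type, and a longest sequence of seven steps.

**Alternative 2:** The cuts are the C1'–carbonyl and the carbonyl–Cα bonds. Aryl iodide A4, which already carries the Z arm, would combine with carbon monoxide A6 and 4-acetoxystyrene A5 under Pd(OAc)2 with a bulky electron-rich phosphine and NEt3. This carbonylative Heck reaction would give A3, which is then freed of acetate and silicon.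
- Merits: the enone is assembled catalytically from simple pieces with E geometry built in, and there is no organolithium step and no amide to prepare.
- Weak points: it does not solve the Z problem, because A4 must be made first by the lactone opening or its equal. The iodide is electron-rich and flanked by two ortho oxygens, so oxidative addition and acyl transfer should be slow, and direct arylation of A5 without uptake of A6 competes. Each catalytic turnover ends in a palladium hydride, the kind of species that turns a Z-styrene into its E isomer. A base-labile acetate must then be removed beside a 2'-oxygenated chalcone.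
- Comparison: as an endgame it is more convergent and avoids strong bases. The chosen plan sets against it a stoichiometric acylation at −78 °C in which nothing present can isomerise the arm, and a bromide from N-bromosuccinimide in place of an iodide.

**Alternative 3:** The cuts are two bonds of ring A, C3'–C4' and C1'–C2', so ring A is made from the styrylpyrone A8 and the lithium dienolate of lactone A9. The dienolate α-carbon would attack the pyrone carbonyl, and the pyrone would open to a keto enolate that acylates on the lactone carbonyl. Aromatisation with release of the tertiary alkoxide would give A7, one desilylation from 18.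
- Merits: it is the shortest route on paper. All five substituents of ring A are placed by construction with no protecting group on that ring, and the Z geometry again comes from a lactone.
- Weak points: the cascade has no close precedent. The dienolate can react at its α or γ carbon, and the pyrone offers C2, C4 (with loss of methoxide), C6 and the styryl terminus. The second bond requires a stabilised enolate to acylate on a lactone, a reversible step. The 2'-hydroxychalcone is born in a strongly basic medium that favours flavanone formation.
- Comparison: if it worked it would clearly be shorter than the chosen plan. The chosen plan sets against it that every step is a known reaction type on a known substrate class, with the single selectivity question in the key step answered by the substrate.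

Key step: step 5

Remark: 2,4,6-trihydroxybenzaldehyde, ethyl (triphenylphosphoranylidene)acetate, methylmagnesium bromide and 4-hydroxycinnamic acid are taken as commercial, the last as its E isomer.

## Route

Step 1
Reactants: 1 2,4,6-trihydroxybenzaldehyde
Product: 2 2,6-dihydroxy-4-methoxybenzaldehyde
Conditions: Me2SO4 (1.0 equiv), K2CO3 (1.0 equiv), acetone, 0 °C to rt
Reagents that add atoms: dimethyl sulfate, COS(=O)(=O)OC
Why: Williamson-type O-methylation; the 4-hydroxyl is para to the formyl group and the most acidic, while the 2- and 6-hydroxyls are tied up in hydrogen bonds to the carbonyl, so one equivalent of base and reagent should methylate O4 alone.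

Step 2
Reactants: 2 2,6-dihydroxy-4-methoxybenzaldehyde; 3 ethyl (triphenylphosphoranylidene)acetate
Product: 5 5-hydroxy-7-methoxycoumarin, via ethyl (E)-2,6-dihydroxy-4-methoxycinnamate 4 (not isolated)
Conditions: PhNEt2, reflux (about 215 °C), N2
Reagents that add atoms: none
Why: Wittig olefination of the salicylaldehyde-type carbonyl by the stabilised ylide gives cinnamate 4, which at this temperature isomerises about its double bond and lactonises with loss of ethanol. Because the two hydroxyls of 2 are equivalent, only one coumarin can result and the methoxy group must sit at C7.

Step 3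
Reactants: 5 5-hydroxy-7-methoxycoumarin
Product: 6 5-(tert-butyldimethylsilyloxy)-7-methoxycoumarin
Conditions: TBSCl (1.2 equiv), imidazole (2.5 equiv), DMF, rt
Reagents that add atoms: tert-butyldimethylsilyl chloride, CC(C)(C)[Si](C)(C)Cl
Why: Standard silylation of a phenol; the silyl ether removes the acidic proton before the Grignard step and later leaves with fluoride at neutral pH.

Step 4
Reactants: 6 5-(tert-butyldimethylsilyloxy)-7-methoxycoumarin
Product: 7 8-bromo-5-(tert-butyldimethylsilyloxy)-7-methoxycoumarin
Conditions: NBS (1.05 equiv), MeCN, 0 °C to rt, dark
Reagents that add atoms: N-bromosuccinimide, O=C1CCC(=O)N1Br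
Why: Electrophilic aromatic bromination; C6 and C8 are each ortho or para to all three ring oxygens and far more nucleophilic than C3. C8 is para to the silyloxy group and free of its bulk, whereas C6 lies beside the tert-butyldimethylsilyl group.

Step 5
Reactants: 7 8-bromo-5-(tert-butyldimethylsilyloxy)-7-methoxycoumarin; 8 methylmagnesium bromide
Product: 11 2-bromo-5-(tert-butyldimethylsilyloxy)-6-[(Z)-3-hydroxy-3-methylbut-1-enyl]-3-methoxyphenol, via cyclic hemiketal bromomagnesium alkoxide 9 (not isolated), via ring-opened (Z)-enone bromomagnesium phenoxide 10 (not isolated)
Conditions: CeCl3 (anhydrous, 3.5 equiv), MeMgBr (3.5 equiv), THF, −78 to 0 °C; pH 7 phosphate buffer, 0 °C; chromatography on Et3N-washed silica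
Reagents that add atoms: methylmagnesium bromide (second equivalent), C[Mg]Br
Why: Two equivalents of 8 are taken up: the first methyl group attacks the lactone carbonyl of 7 and gives the 2-methylchromen-2-olate 9, whose C2–O1 bond can break to release the (Z)-enone phenoxide 10, and the second methyl group attacks the ketone carbonyl of 10, so that the neutral quench delivers diol 11. The closest known reaction type is the exhaustive methylation of coumarins by methyl Grignard reagents, a classical entry to cis-configured o-hydroxystyryl dimethyl carbinols that are ordinarily dehydrated on purpose to 2,2-dimethylchromenes. No ring closes and no stereocentre is formed, so the only stereochemical element is the alkene geometry. It is Z because C3=C4 is part of the six-membered ring until the lactone C–O bond breaks, and at or below 0 °C the released enone is consumed before it can isomerise. The step needs attack at the carbonyl rather than at C4: the oxophilic reagent formed from MeMgBr and CeCl3 favours this, the donor oxygens at C5 and C7 make C4 a poor acceptor, and the silyloxy group peri to C4 shields it. The aryl bromide and the aryl silyl ether do not react with the methyl reagent at these temperatures. The buffered quench and amine-washed silica keep the allylic carbinol from ionising and closing onto the phenol.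

Step 6
Reactants: 12 (E)-4-hydroxycinnamic acid
Product: 13 (E)-3-(4-hydroxyphenyl)-N-methoxy-N-methylprop-2-enamide
Conditions: MeNH(OMe)·HCl (1.3 equiv), EDC·HCl (1.3 equiv), HOBt (cat.), iPr2NEt (2.6 equiv), DMF, 0 °C to rt
Reagents that add atoms: N,O-dimethylhydroxylamine hydrochloride, CNOC.Cl
Why: Carbodiimide amide coupling; the amine outcompetes the free phenol for the activated ester, and the E geometry of 12 is untouched.

Step 7
Reactants: 13 (E)-3-(4-hydroxyphenyl)-N-methoxy-N-methylprop-2-enamide
Product: 14 (E)-3-[4-(tert-butyldimethylsilyloxy)phenyl]-N-methoxy-N-methylprop-2-enamide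
Conditions: TBSCl (1.2 equiv), imidazole (2.5 equiv), DMF, rt
Reagents that add atoms: tert-butyldimethylsilyl chloride, CC(C)(C)[Si](C)(C)Cl
Why: Standard phenol silylation; it removes the last acidic proton from the acylating partner and matches the silyl ether on ring A, so one fluoride step ends the synthesis.

Step 8
Reactants: 11 2-bromo-5-(tert-butyldimethylsilyloxy)-6-[(Z)-3-hydroxy-3-methylbut-1-enyl]-3-methoxyphenol; 14 (E)-3-[4-(tert-butyldimethylsilyloxy)phenyl]-N-methoxy-N-methylprop-2-enamide
Product: 17 (E)-1-[4-(tert-butyldimethylsilyloxy)-2-hydroxy-3-[(Z)-3-hydroxy-3-methylbut-1-enyl]-6-methoxyphenyl]-3-[4-(tert-butyldimethylsilyloxy)phenyl]prop-2-en-1-one, via trilithiated aryl species 15 (not isolated), via tetrahedral lithium hemiaminal adduct 16 (not isolated)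
Conditions: MeLi (2.1 equiv), THF, −78 °C; t-BuLi (2.1 equiv), −78 °C; then 14 (1.2 equiv), −78 to −20 °C; pH 7 phosphate buffer
Reagents that add atoms: none
Why: Bromine–lithium exchange followed by Weinreb ketone synthesis. MeLi first turns the phenol and the carbinol into lithium salts, so aryllithium 15 has no proton to take and, with a lithium phenoxide instead of a silyl ether beside the metal, cannot suffer a retro-Brook shift of silicon from oxygen to carbon. The chelated adduct 16 holds until the neutral quench, so the enone never meets the aryllithium, and both alkene geometries are carried through unchanged.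

Step 9
Reactants: 17 (E)-1-[4-(tert-butyldimethylsilyloxy)-2-hydroxy-3-[(Z)-3-hydroxy-3-methylbut-1-enyl]-6-methoxyphenyl]-3-[4-(tert-butyldimethylsilyloxy)phenyl]prop-2-en-1-one
Product: 18 (E)-1-[2,4-dihydroxy-3-[(Z)-3-hydroxy-3-methylbut-1-enyl]-6-methoxyphenyl]-3-(4-hydroxyphenyl)prop-2-en-1-one
Conditions: TBAF (2.5 equiv), AcOH (2.5 equiv), THF, 0 °C
Reagents that add atoms: none
Why: Fluoride cleavage of the two aryl silyl ethers. Acetic acid keeps the liberated phenoxides protonated, so the 2'-oxygen should not add to the enone to give a flavanone, and the medium is far too weakly acidic to ionise the allylic carbinol.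

## Compound list

1 | 2,4,6-trihydroxybenzaldehyde | O=Cc1c(O)cc(O)cc1O | starting material
2 | 2,6-dihydroxy-4-methoxybenzaldehyde | COc1cc(O)c(C=O)c(O)c1 | intermediate
3 | ethyl (triphenylphosphoranylidene)acetate | CCOC(=O)C=P(c1ccccc1)(c1ccccc1)c1ccccc1 | starting material
4 | ethyl (E)-3-(2,6-dihydroxy-4-methoxyphenyl)prop-2-enoate | CCOC(=O)/C=C/c1c(O)cc(OC)cc1O | intermediate
5 | 5-hydroxy-7-methoxycoumarin (5-hydroxy-7-methoxy-2H-chromen-2-one) | O=C1C=Cc2c(O)cc(OC)cc2O1 | intermediate
6 | 5-(tert-butyldimethylsilyloxy)-7-methoxycoumarin | O=C1C=Cc2c(O[Si](C)(C)C(C)(C)C)cc(OC)cc2O1 | intermediate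
7 | 8-bromo-5-(tert-butyldimethylsilyloxy)-7-methoxycoumarin | O=C1C=Cc2c(O[Si](C)(C)C(C)(C)C)cc(OC)c(Br)c2O1 | intermediate
8 | methylmagnesium bromide | C[Mg]Br | starting material
9 | bromomagnesium 8-bromo-5-(tert-butyldimethylsilyloxy)-7-methoxy-2-methyl-2H-chromen-2-olate (C2 of either configuration, transient) | CC1(O[Mg]Br)C=Cc2c(O[Si](C)(C)C(C)(C)C)cc(OC)c(Br)c2O1 | intermediate
10 | bromomagnesium 2-bromo-5-(tert-butyldimethylsilyloxy)-3-methoxy-6-[(Z)-3-oxobut-1-enyl]phenolate | CC(=O)/C=C\c1c(O[Si](C)(C)C(C)(C)C)cc(OC)c(Br)c1O[Mg]Br | intermediate
11 | 2-bromo-5-(tert-butyldimethylsilyloxy)-6-[(Z)-3-hydroxy-3-methylbut-1-enyl]-3-methoxyphenol | COc1cc(O[Si](C)(C)C(C)(C)C)c(/C=C\C(C)(C)O)c(O)c1Br | intermediate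
12 | (E)-4-hydroxycinnamic acid | O=C(O)/C=C/c1ccc(O)cc1 | starting material
13 | (E)-3-(4-hydroxyphenyl)-N-methoxy-N-methylprop-2-enamide | CON(C)C(=O)/C=C/c1ccc(O)cc1 | intermediate
14 | (E)-3-[4-(tert-butyldimethylsilyloxy)phenyl]-N-methoxy-N-methylprop-2-enamide | CON(C)C(=O)/C=C/c1ccc(O[Si](C)(C)C(C)(C)C)cc1 | intermediate
15 | lithium 3-(tert-butyldimethylsilyloxy)-6-lithio-2-[(Z)-3-(lithiooxy)-3-methylbut-1-enyl]-5-methoxyphenolate (11 with Br, phenol H and carbinol H replaced by Li) | COc1cc(O[Si](C)(C)C(C)(C)C)c(/C=C\C(C)(C)O[Li])c(O[Li])c1[Li] | intermediate
16 | trilithium salt of the N-methoxy-N-methyl hemiaminal from 15 and 14 (hemiaminal carbon of either configuration, transient) | COc1cc(O[Si](C)(C)C(C)(C)C)c(/C=C\C(C)(C)O[Li])c(O[Li])c1C(O[Li])(N(C)OC)/C=C/c1ccc(O[Si](C)(C)C(C)(C)C)cc1 | intermediate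
17 | (E)-1-[4-(tert-butyldimethylsilyloxy)-2-hydroxy-3-[(Z)-3-hydroxy-3-methylbut-1-enyl]-6-methoxyphenyl]-3-[4-(tert-butyldimethylsilyloxy)phenyl]prop-2-en-1-one | COc1cc(O[Si](C)(C)C(C)(C)C)c(/C=C\C(C)(C)O)c(O)c1C(=O)/C=C/c1ccc(O[Si](C)(C)C(C)(C)C)cc1 | intermediate
18 | (E)-1-[2,4-dihydroxy-3-[(Z)-3-hydroxy-3-methylbut-1-enyl]-6-methoxyphenyl]-3-(4-hydroxyphenyl)prop-2-en-1-one | COc1cc(O)c(/C=C\C(C)(C)O)c(O)c1C(=O)/C=C/c1ccc(O)cc1 | target

## Step count and least certain steps

Total: 9 steps. Longest linear sequence: 7 steps (steps 1, 2, 3, 4, 5, 8, 9); steps 6 and 7 form the side branch to 14.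

**Step 5 (key step).** The most likely failure is closure of the Z-diol onto its own phenol during quench or chromatography, because the allylic carbinol next to an electron-rich arene ionises on the slightest acid. Conjugate addition of methyl at C4 is the lesser risk. The fallback sets out from 7 and comes back to the route at 18, and it never exposes the free diol. After the double addition, the bromomagnesium alkoxide and phenoxide are silylated in the flask with Me3SiCl and imidazole before any aqueous contact, giving the bis(trimethylsilyl) ether F1. MeLi (1 equiv, −78 °C) cleaves only the aryl O–SiMe3 bond of F1 to the lithium phenoxide, and t-BuLi then gives the dilithio species F2. Acylation of F2 with 14 gives the ketone F3, which still carries its trimethylsilyl ether on the carbinol, and TBAF/AcOH removes all three silyl groups from F3 to give 18.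

**Step 8.** The aggregated trianion 15 may transfer slowly to the amide. Warming then opens the way to base-induced loss of formaldehyde from the N-methoxy group, or to conjugate addition. The fallback sets out from 11 and 14 and comes back to the route at 17, using a more electrophilic partner at −78 °C. i-Bu2AlH reduces 14 to (E)-3-[4-(tert-butyldimethylsilyloxy)phenyl]prop-2-enal F4. Species 15, made from 11 as before, adds to F4 to give the racemic diallylic carbinol F5. MnO2 in CH2Cl2, used at once on crude F5, oxidises the doubly activated secondary alcohol to 17 and leaves the tertiary carbinol alone.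

**Step 4.** Site selectivity may be poor: the halogen may go partly to C6 or enter twice, since both free positions of the carbocycle are strongly activated. The fallback sets out from 5 and comes back to the route at 7, changing the directing group. NBS brominates the free phenol 5, where the hydroxyl directs para to C8, giving 8-bromo-5-hydroxy-7-methoxycoumarin F6. Silylation of F6 as in step 3 gives 7.

**Step 1.** Over-alkylation is the risk: once O4 is methylated, a second methyl group can enter at a chelated hydroxyl, and unchanged triol remains. The fallback sets out from 1 and comes back to the route at 2, replacing selective alkylation by selective dealkylation. Exhaustive methylation (Me2SO4, K2CO3, acetone, reflux) gives 2,4,6-trimethoxybenzaldehyde F7. AlCl3 (excess, CH2Cl2) cleaves only the two methyl ethers of F7 that chelate to the formyl group, giving 2.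

## Further compounds

F1 | step 5 | [2-bromo-5-(tert-butyldimethylsilyloxy)-3-methoxy-6-[(Z)-3-methyl-3-(trimethylsilyloxy)but-1-enyl]phenoxy]trimethylsilane | COc1cc(O[Si](C)(C)C(C)(C)C)c(/C=C\C(C)(C)O[Si](C)(C)C)c(O[Si](C)(C)C)c1Br
F2 | step 5 | lithium 3-(tert-butyldimethylsilyloxy)-6-lithio-5-methoxy-2-[(Z)-3-methyl-3-(trimethylsilyloxy)but-1-enyl]phenolate | COc1cc(O[Si](C)(C)C(C)(C)C)c(/C=C\C(C)(C)O[Si](C)(C)C)c(O[Li])c1[Li]
F3 | step 5 | (E)-1-[4-(tert-butyldimethylsilyloxy)-2-hydroxy-6-methoxy-3-[(Z)-3-methyl-3-(trimethylsilyloxy)but-1-enyl]phenyl]-3-[4-(tert-butyldimethylsilyloxy)phenyl]prop-2-en-1-one | COc1cc(O[Si](C)(C)C(C)(C)C)c(/C=C\C(C)(C)O[Si](C)(C)C)c(O)c1C(=O)/C=C/c1ccc(O[Si](C)(C)C(C)(C)C)cc1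
F4 | step 8 | (E)-3-[4-(tert-butyldimethylsilyloxy)phenyl]prop-2-enal | O=C/C=C/c1ccc(O[Si](C)(C)C(C)(C)C)cc1
F5 | step 8 | (E)-1-[4-(tert-butyldimethylsilyloxy)-2-hydroxy-3-[(Z)-3-hydroxy-3-methylbut-1-enyl]-6-methoxyphenyl]-3-[4-(tert-butyldimethylsilyloxy)phenyl]prop-2-en-1-ol (racemic) | COc1cc(O[Si](C)(C)C(C)(C)C)c(/C=C\C(C)(C)O)c(O)c1C(O)/C=C/c1ccc(O[Si](C)(C)C(C)(C)C)cc1
F6 | step 4 | 8-bromo-5-hydroxy-7-methoxycoumarin | O=C1C=Cc2c(O)cc(OC)c(Br)c2O1
F7 | step 1 | 2,4,6-trimethoxybenzaldehyde | COc1cc(OC)c(C=O)c(OC)c1
A1 | alternative 1 | the target as its cyclic 2'-O,carbinol-O-diphenylsilylene derivative, tert-butyldimethylsilylated at the other two phenols | COc1cc(O[Si](C)(C)C(C)(C)C)c2/C=C\C(C)(C)O[Si](c3ccccc3)(c3ccccc3)Oc2c1C(=O)/C=C/c1ccc(O[Si](C)(C)C(C)(C)C)cc1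
A2 | alternative 1 | (E)-1-[4-(tert-butyldimethylsilyloxy)-3-ethenyl-6-methoxy-2-[(2-methylbut-3-en-2-yloxy)diphenylsilyloxy]phenyl]-3-[4-(tert-butyldimethylsilyloxy)phenyl]prop-2-en-1-one | COc1cc(O[Si](C)(C)C(C)(C)C)c(C=C)c(O[Si](c2ccccc2)(c2ccccc2)OC(C)(C)C=C)c1C(=O)/C=C/c1ccc(O[Si](C)(C)C(C)(C)C)cc1
A3 | alternative 2 | 4-O-acetyl-2',4'-bis-O-(tert-butyldimethylsilyl) derivative of the target | COc1cc(O[Si](C)(C)C(C)(C)C)c(/C=C\C(C)(C)O)c(O[Si](C)(C)C(C)(C)C)c1C(=O)/C=C/c1ccc(OC(C)=O)cc1
A4 | alternative 2 | (Z)-4-[2,6-bis(tert-butyldimethylsilyloxy)-3-iodo-4-methoxyphenyl]-2-methylbut-3-en-2-ol | COc1cc(O[Si](C)(C)C(C)(C)C)c(/C=C\C(C)(C)O)c(O[Si](C)(C)C(C)(C)C)c1I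
A5 | alternative 2 | 4-acetoxystyrene | CC(=O)Oc1ccc(C=C)cc1
A6 | alternative 2 | carbon monoxide | [C-]#[O+]
A7 | alternative 3 | the target tert-butyldimethylsilylated at the ring B phenol | COc1cc(O)c(/C=C\C(C)(C)O)c(O)c1C(=O)/C=C/c1ccc(O[Si](C)(C)C(C)(C)C)cc1
A8 | alternative 3 | 6-[(E)-2-[4-(tert-butyldimethylsilyloxy)phenyl]ethenyl]-4-methoxy-2H-pyran-2-one | COC1=CC(=O)OC(/C=C/c2ccc(O[Si](C)(C)C(C)(C)C)cc2)=C1
A9 | alternative 3 | 6,6-dimethyl-3,6-dihydro-2H-pyran-2-one | CC1(C)C=CCC(=O)O1
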